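Everything rests on disconnecting the conjugated C9=C10–C1=C2 diene that spans rings A and B and pivots on the fusion carbon C10 beside quaternary C5. In one operation a ruthenium carbene is passed from a C9 vinyl carbinol through a C10≡C1 ethynyl group on C5 to a C2 propenyl group, closing ring B and then ring A and leaving exactly this diene. The precursor is an open-chain dienyne that already carries the C3, C4, C5 stereotriad (Ireland–Claisen rearrangement for C4/C5, Felkin–Anh reduction for C3, C3 as silyl ether) and a free C8 hydroxyl. Oxidation at C8, the C7 isopropylidene and the dienoate ester follow.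

Key step: step 11

Remark on numbering: ring atoms carry eremophilane numbers (ring A: C1, C2, C3, C4, C5, C10; ring B: C5, C6, C7, C8, C9, C10), also in the open-chain compounds.
Remark on C8: the acrolein addition of step 10 cannot control C8, so 19, 20 and 21 are mixtures of the two C8 epimers and are written without a descriptor there; both converge on ketone 22 (the same holds for C7 in 24 and 25).
Remark on the design of 20: the alkyne stays terminal (C1 must end as CH), the C8 hydroxyl stays free, C3 carries a bulky silyl ether, and the C2 terminus is an (E)-propenyl group that loads slowly and leaves as propene.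
Assumption: the (4S,5S)-diazaborolidine controller of step 3 is taken to give the (2R,3R)-acid 8; if a first run shows the opposite sense, the (4R,5R)-controller is used and nothing else changes.

Step 1
Reactants: 1 (E)-3-methylpent-2-en-4-yn-1-ol
Product: 3 (E)-3-methyl-5-(trimethylsilyl)pent-2-en-4-yn-1-ol, via O,C-bis(trimethylsilyl) derivative 2 (not isolated)
Conditions: n-BuLi (2.1 equiv), THF, −78 °C; Me3SiCl (2.2 equiv), −78 °C to rt; 1 M HCl, rt
Reagents that add atoms: chlorotrimethylsilane, C[Si](C)(C)Cl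
Why: Acetylide C-silylation: the alkoxide–acetylide dianion is silylated at both sites and dilute acid then hydrolyses only the labile O–Si bond, so the acidic alkyne C–H is masked for the organolithium steps ahead.

Step 2
Reactants: 3 (E)-3-methyl-5-(trimethylsilyl)pent-2-en-4-yn-1-ol; 4 propanoyl chloride
Product: 5 (E)-3-methyl-5-(trimethylsilyl)pent-2-en-4-yn-1-yl propanoate
Conditions: Et3N, DMAP (cat.), CH2Cl2, 0 °C
Reagents that add atoms: none
Why: DMAP-catalysed O-acylation of a primary allylic alcohol by an acid chloride (nucleophilic acyl substitution) installs the propanoate whose α-carbon becomes C4.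

Step 3
Reactants: 5 (E)-3-methyl-5-(trimethylsilyl)pent-2-en-4-yn-1-yl propanoate
Product: 8 (2R,3R)-2,3-dimethyl-3-[(trimethylsilyl)ethynyl]pent-4-enoic acid, via boron ketene acetal 6 (not isolated), via acyloxyborane 7 (not isolated)
Conditions: (4S,5S)-2-bromo-4,5-diphenyl-1,3-bis{[3,5-bis(trifluoromethyl)phenyl]sulfonyl}-1,3,2-diazaborolidine (1.2 equiv), Et3N, toluene–hexane, −78 °C; then −20 to 4 °C, several days; aqueous work-up
Reagents that add atoms: none
Why: Enantioselective boron-enolate Ireland–Claisen rearrangement: Et3N in the non-polar medium gives the ketene acetal with the C-methyl cis to the allyloxy oxygen, the [3,3] shift through a chair with the (E)-alkene places both methyl groups axial and the alkynyl group equatorial, which fixes the C4/C5 relative configuration (both methyls on one face of the later ring A), and the C2-symmetric sulfonamide ligand on boron selects the enolate face and so the absolute configuration.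

Step 4
Reactants: 8 (2R,3R)-2,3-dimethyl-3-[(trimethylsilyl)ethynyl]pent-4-enoic acid
Product: 10 (2R,3R)-N-methoxy-N,2,3-trimethyl-3-[(trimethylsilyl)ethynyl]pent-4-enamide, via acyl imidazole 9 (not isolated)
Conditions: 1,1'-carbonyldiimidazole, CH2Cl2, rt; then MeNH(OMe)·HCl, rt to 40 °C
Reagents that add atoms: N,O-dimethylhydroxylamine hydrochloride, CNOC.Cl
Why: Amide coupling through the acyl imidazole (carbonyldiimidazole activation) gives the N-methoxy-N-methylamide without any base able to epimerise C4.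

Step 5
Reactants: 10 (2R,3R)-N-methoxy-N,2,3-trimethyl-3-[(trimethylsilyl)ethynyl]pent-4-enamide
Product: 11 (2E,5R,6R)-5,6-dimethyl-6-[(trimethylsilyl)ethynyl]octa-2,7-dien-4-one
Conditions: (E)-1-bromoprop-1-ene, t-BuLi (2 equiv per bromide), Et2O, −78 °C; then 10, THF, −78 to 0 °C; cold 1 M HCl
Reagents that add atoms: (E)-prop-1-enyllithium, C/C=C/[Li], made in the flask from (E)-1-bromoprop-1-ene, C/C=C/Br
Why: Weinreb ketone synthesis: the vinyllithium formed by bromine–lithium exchange with retention of the E geometry adds only once, because the chelated tetrahedral adduct survives until the acidic quench.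

Step 6
Reactants: 11 (2E,5R,6R)-5,6-dimethyl-6-[(trimethylsilyl)ethynyl]octa-2,7-dien-4-one
Product: 12 (2E,4S,5R,6R)-5,6-dimethyl-6-[(trimethylsilyl)ethynyl]octa-2,7-dien-4-ol
Conditions: LiBH(sec-Bu)3, THF, −78 °C; aq. NH4Cl
Reagents that add atoms: none
Why: Felkin–Anh 1,2-reduction: the bulky borohydride attacks the carbonyl anti to the quaternary C5 substituent of C4 and past the C4 hydrogen, which should give the (3S) carbinol, and a β-substituted acyclic enone takes hydride at the carbonyl carbon with this reagent.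

Step 7
Reactants: 12 (2E,4S,5R,6R)-5,6-dimethyl-6-[(trimethylsilyl)ethynyl]octa-2,7-dien-4-ol
Product: 13 tert-butyl{[(2E,4S,5R,6R)-5,6-dimethyl-6-[(trimethylsilyl)ethynyl]octa-2,7-dien-4-yl]oxy}dimethylsilane
Conditions: t-BuMe2SiOTf, 2,6-lutidine, CH2Cl2, −78 to 0 °C
Reagents that add atoms: tert-butyldimethylsilyl trifluoromethanesulfonate, CC(C)(C)[Si](C)(C)OS(=O)(=O)C(F)(F)F
Why: Silylation of a hindered secondary alcohol with a silyl triflate and a non-nucleophilic pyridine base; the bulky ether later screens the C2 propenyl group.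

Step 8
Reactants: 13 tert-butyl{[(2E,4S,5R,6R)-5,6-dimethyl-6-[(trimethylsilyl)ethynyl]octa-2,7-dien-4-yl]oxy}dimethylsilane
Product: 15 (3R,4R,5S,6E)-5-[(tert-butyldimethylsilyl)oxy]-3,4-dimethyl-3-[(trimethylsilyl)ethynyl]oct-6-en-1-ol, via B-alkyl-9-borabicyclononane 14 (not isolated)
Conditions: 9-BBN (1.2 equiv), THF, 0 °C to rt; then 30% H2O2, aq. NaOAc, 0 °C to rt
Reagents that add atoms: hydrogen peroxide, OO
Why: Hydroboration–oxidation: the bulky dialkylborane adds anti-Markovnikov to the monosubstituted C6=C7 vinyl group much faster than to the 1,2-disubstituted propenyl group or the silylalkyne, and the buffered peroxide oxidation spares the C(sp)–Si bond.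

Step 9
Reactants: 15 (3R,4R,5S,6E)-5-[(tert-butyldimethylsilyl)oxy]-3,4-dimethyl-3-[(trimethylsilyl)ethynyl]oct-6-en-1-ol
Product: 16 tert-butyl{[(2E,4S,5R,6R)-8-iodo-5,6-dimethyl-6-[(trimethylsilyl)ethynyl]oct-2-en-4-yl]oxy}dimethylsilane
Conditions: I2, PPh3, imidazole, CH2Cl2, 0 °C to rt
Reagents that add atoms: iodine, II
Why: Appel-type iodination: the unhindered primary alcohol is converted into the iodide by SN2 displacement of the oxyphosphonium group.

Step 10
Reactants: 16 tert-butyl{[(2E,4S,5R,6R)-8-iodo-5,6-dimethyl-6-[(trimethylsilyl)ethynyl]oct-2-en-4-yl]oxy}dimethylsilane; 17 acrolein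
Product: 20 (6R,7R,8S,9E)-8-[(tert-butyldimethylsilyl)oxy]-6-ethynyl-6,7-dimethylundeca-1,9-dien-3-ol (both C3 epimers of the chain, that is C8 epimers), via alkyllithium 18 (not isolated), via silylalkyne carbinol 19 (not isolated)
Conditions: t-BuLi (2.1 equiv), Et2O–pentane, −78 °C; acrolein, −78 °C; then MeOH, K2CO3, rt
Reagents that add atoms: none
Why: Iodine–lithium exchange, 1,2-addition of the primary alkyllithium to the enal and base-catalysed methanolysis of the C(sp)–Si bond in the same flask; the C8 carbinol forms without control, which is harmless because it is oxidised in step 12.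

Step 11
Reactants: 20 (6R,7R,8S,9E)-8-[(tert-butyldimethylsilyl)oxy]-6-ethynyl-6,7-dimethylundeca-1,9-dien-3-ol
Product: 21 (4aR,5R,6S)-6-[(tert-butyldimethylsilyl)oxy]-4a,5-dimethyl-2,3,4,4a,5,6-hexahydronaphthalen-2-ol (eremophilane numbering: 3S,4R,5R; both C8 epimers)
Conditions: second-generation Grubbs catalyst RuCl2(=CHPh)(H2IMes)(PCy3) (5–10 mol %), degassed CH2Cl2 (0.005 M), 40 °C, argon
Reagents that add atoms: none
Why: The ruthenium alkylidene forms at the unhindered C9 vinyl group, adds to the C10≡C1 triple bond through a ruthenacyclobutene whose opening leaves the C9=C10 bond and a vinylcarbene on C1, and that carbene then undergoes ring-closing alkene metathesis with the C2 propenyl group, releasing propene and an ethylidene that carries the chain. The closest known reaction type is ruthenium-catalysed tandem dienyne (ene–yne–ene) ring-closing metathesis to fused bicyclic 1,3-dienes. Ring B (C5, C6, C7, C8, C9, C10) closes in the exo mode of enyne metathesis as a six-membered ring, and ring A (C1, C2, C3, C4, C5, C10) closes by six-membered ring-closing metathesis of the C1 carbene onto C2. No stereocentre is created: C3, C4 and C5 are bystanders and the C8 epimer mixture passes through unchanged. The step needs initiation at C9 before C2 and exo closure onto C10; the monosubstituted vinyl carbinol should load far faster than the 1,2-disubstituted propenyl group screened by the silyl ether and the C4 methyl, exo closure to a six-membered ring is the normal mode at this tether length, and high dilution keeps cross metathesis down.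

Step 12
Reactants: 21 (4aR,5R,6S)-6-[(tert-butyldimethylsilyl)oxy]-4a,5-dimethyl-2,3,4,4a,5,6-hexahydronaphthalen-2-ol
Product: 22 (4aR,5R,6S)-6-[(tert-butyldimethylsilyl)oxy]-4a,5-dimethyl-4,4a,5,6-tetrahydronaphthalen-2(3H)-one
Conditions: activated MnO2 (excess), CH2Cl2, rt
Reagents that add atoms: none
Why: MnO2 oxidation of an allylic (dienylic) alcohol: both C8 epimers converge on the one conjugated dienone and the silyl ether is untouched.

Step 13
Reactants: 22 (4aR,5R,6S)-6-[(tert-butyldimethylsilyl)oxy]-4a,5-dimethyl-4,4a,5,6-tetrahydronaphthalen-2(3H)-one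
Product: 24 (4aR,5R,6S)-6-[(tert-butyldimethylsilyl)oxy]-3-(2-hydroxypropan-2-yl)-4a,5-dimethyl-4,4a,5,6-tetrahydronaphthalen-2(3H)-one (C7 epimers), via lithium dienolate 23 (not isolated)
Conditions: LiN(iPr)2, THF, −78 °C; acetone (excess), −78 °C; AcOH, −78 °C
Reagents that add atoms: acetone, CC(C)=O
Why: Kinetic deprotonation at C7, the only α-carbon that bears hydrogen, gives the cross-conjugated lithium enolate, which adds to acetone in an aldol addition, and the cold acidic quench forestalls retro-aldol cleavage.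

Step 14
Reactants: 24 (4aR,5R,6S)-6-[(tert-butyldimethylsilyl)oxy]-3-(2-hydroxypropan-2-yl)-4a,5-dimethyl-4,4a,5,6-tetrahydronaphthalen-2(3H)-one
Product: 26 (4aR,5R,6S)-6-[(tert-butyldimethylsilyl)oxy]-4a,5-dimethyl-3-(propan-2-ylidene)-4,4a,5,6-tetrahydronaphthalen-2(3H)-one, via tertiary mesylate 25 (not isolated)
Conditions: MeSO2Cl, Et3N (excess), DMAP (cat.), CH2Cl2, 0 °C to rt
Reagents that add atoms: none
Why: Mesylation of the tertiary aldol hydroxyl followed by E1cB elimination through the C7 enolate can only place the new double bond between C7 and the carbinol carbon, which gives the conjugated isopropylidene group and not the isopropenyl isomer.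

Step 15
Reactants: 26 (4aR,5R,6S)-6-[(tert-butyldimethylsilyl)oxy]-4a,5-dimethyl-3-(propan-2-ylidene)-4,4a,5,6-tetrahydronaphthalen-2(3H)-one
Product: 27 (4aR,5R,6S)-6-hydroxy-4a,5-dimethyl-3-(propan-2-ylidene)-4,4a,5,6-tetrahydronaphthalen-2(3H)-one
Conditions: HF·pyridine, THF–pyridine, 0 °C to rt
Reagents that add atoms: none
Why: Fluoride-mediated silyl ether cleavage (Si–F bond formation) under buffered, weakly acidic conditions frees the C3 hydroxyl without exposing the trienone to base.

Step 16
Reactants: 28 (S)-2-methylbutan-1-ol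
Product: 29 (S)-2-methylbutanal
Conditions: NaOCl (aq.), TEMPO (cat.), KBr (cat.), NaHCO3, CH2Cl2–H2O, 0 °C; distilled and used at once
Reagents that add atoms: none
Why: Anelli oxidation (oxoammonium catalysis with bleach) stops at the aldehyde under buffered two-phase conditions that do not enolise the α-stereocentre.

Step 17
Reactants: 29 (S)-2-methylbutanal
Product: 30 ethyl (2E,4E,6S)-6-methylocta-2,4-dienoate
Conditions: triethyl 4-phosphonocrotonate, LiN(SiMe3)2, THF, −78 °C; then 29, −78 to 0 °C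
Reagents that add atoms: ethyl (E)-4-(diethoxyphosphoryl)but-2-enoate, CCOC(=O)/C=C/CP(=O)(OCC)OCC
Why: Vinylogous Horner–Wadsworth–Emmons olefination: the stabilised phosphonate anion gives the (4E) alkene and keeps the (2E) geometry, at a temperature low enough that the α-branched aldehyde is not epimerised.

Step 18
Reactants: 30 ethyl (2E,4E,6S)-6-methylocta-2,4-dienoate
Product: 31 (2E,4E,6S)-6-methylocta-2,4-dienoic acid
Conditions: LiOH, THF–MeOH–H2O, rt; then 1 M HCl
Reagents that add atoms: lithium hydroxide, [Li+].[OH-]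
Why: Saponification (acyl substitution by hydroxide) cleaves the ethyl ester, and the C6 stereocentre is not acidic under these conditions.

Step 19
Reactants: 27 (4aR,5R,6S)-6-hydroxy-4a,5-dimethyl-3-(propan-2-ylidene)-4,4a,5,6-tetrahydronaphthalen-2(3H)-one; 31 (2E,4E,6S)-6-methylocta-2,4-dienoic acid
Product: 33 (1R,2S,8aR)-1,8a-dimethyl-6-oxo-7-(propan-2-ylidene)-1,2,6,7,8,8a-hexahydronaphthalen-2-yl (2E,4E,6S)-6-methylocta-2,4-dienoate (CNP0215744.1), via mixed anhydride 32 (not isolated)
Conditions: 31, 2,4,6-trichlorobenzoyl chloride, Et3N, toluene, rt; then 27, DMAP, rt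
Reagents that add atoms: none
Why: Yamaguchi esterification: DMAP opens the mixed anhydride at the dienoyl carbonyl and the hindered C3 alcohol attacks the acylpyridinium ion, so the C3–O bond is never broken and its configuration is retained.

Compound list
1 | (E)-3-methylpent-2-en-4-yn-1-ol | C#C/C(C)=C/CO | starting material
2 | trimethyl{[(E)-3-methyl-5-(trimethylsilyl)pent-2-en-4-yn-1-yl]oxy}silane | C[Si](C)(C)C#C/C(C)=C/CO[Si](C)(C)C | intermediate
3 | (E)-3-methyl-5-(trimethylsilyl)pent-2-en-4-yn-1-ol | C[Si](C)(C)C#C/C(C)=C/CO | intermediate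
4 | propanoyl chloride | CCC(=O)Cl | starting material
5 | (E)-3-methyl-5-(trimethylsilyl)pent-2-en-4-yn-1-yl propanoate | CCC(=O)OC/C=C(C)/C#C[Si](C)(C)C | intermediate
6 | (4S,5S)-2-{[(Z)-1-{[(E)-3-methyl-5-(trimethylsilyl)pent-2-en-4-yn-1-yl]oxy}prop-1-en-1-yl]oxy}-4,5-diphenyl-1,3-bis{[3,5-bis(trifluoromethyl)phenyl]sulfonyl}-1,3,2-diazaborolidine (C-methyl cis to the allyloxy oxygen) | C/C=C(/OB1N(S(=O)(=O)c2cc(cc(c2)C(F)(F)F)C(F)(F)F)[C@@H](c2ccccc2)[C@H](c2ccccc2)N1S(=O)(=O)c2cc(cc(c2)C(F)(F)F)C(F)(F)F)\OC/C=C(C)/C#C[Si](C)(C)C | intermediate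
7 | (4S,5S)-4,5-diphenyl-1,3-bis{[3,5-bis(trifluoromethyl)phenyl]sulfonyl}-1,3,2-diazaborolidin-2-yl (2R,3R)-2,3-dimethyl-3-[(trimethylsilyl)ethynyl]pent-4-enoate | C=C[C@@](C)(C#C[Si](C)(C)C)[C@@H](C)C(=O)OB1N(S(=O)(=O)c2cc(cc(c2)C(F)(F)F)C(F)(F)F)[C@@H](c2ccccc2)[C@H](c2ccccc2)N1S(=O)(=O)c2cc(cc(c2)C(F)(F)F)C(F)(F)F | intermediate
8 | (2R,3R)-2,3-dimethyl-3-[(trimethylsilyl)ethynyl]pent-4-enoic acid | C=C[C@@](C)(C#C[Si](C)(C)C)[C@@H](C)C(=O)O | intermediate
9 | (2R,3R)-1-(1H-imidazol-1-yl)-2,3-dimethyl-3-[(trimethylsilyl)ethynyl]pent-4-en-1-one | C=C[C@@](C)(C#C[Si](C)(C)C)[C@@H](C)C(=O)n1ccnc1 | intermediate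
10 | (2R,3R)-N-methoxy-N,2,3-trimethyl-3-[(trimethylsilyl)ethynyl]pent-4-enamide | C=C[C@@](C)(C#C[Si](C)(C)C)[C@@H](C)C(=O)N(C)OC | intermediate
11 | (2E,5R,6R)-5,6-dimethyl-6-[(trimethylsilyl)ethynyl]octa-2,7-dien-4-one | C=C[C@@](C)(C#C[Si](C)(C)C)[C@@H](C)C(=O)/C=C/C | intermediate
12 | (2E,4S,5R,6R)-5,6-dimethyl-6-[(trimethylsilyl)ethynyl]octa-2,7-dien-4-ol | C=C[C@@](C)(C#C[Si](C)(C)C)[C@@H](C)[C@@H](O)/C=C/C | intermediate
13 | tert-butyl{[(2E,4S,5R,6R)-5,6-dimethyl-6-[(trimethylsilyl)ethynyl]octa-2,7-dien-4-yl]oxy}dimethylsilane | C=C[C@@](C)(C#C[Si](C)(C)C)[C@@H](C)[C@@H](O[Si](C)(C)C(C)(C)C)/C=C/C | intermediate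
14 | 9-[(3R,4R,5S,6E)-5-[(tert-butyldimethylsilyl)oxy]-3,4-dimethyl-3-[(trimethylsilyl)ethynyl]oct-6-en-1-yl]-9-borabicyclo[3.3.1]nonane | C(C[C@@](C)(C#C[Si](C)(C)C)[C@@H](C)[C@@H](O[Si](C)(C)C(C)(C)C)/C=C/C)B1C2CCCC1CCC2 | intermediate
15 | (3R,4R,5S,6E)-5-[(tert-butyldimethylsilyl)oxy]-3,4-dimethyl-3-[(trimethylsilyl)ethynyl]oct-6-en-1-ol | OCC[C@@](C)(C#C[Si](C)(C)C)[C@@H](C)[C@@H](O[Si](C)(C)C(C)(C)C)/C=C/C | intermediate
16 | tert-butyl{[(2E,4S,5R,6R)-8-iodo-5,6-dimethyl-6-[(trimethylsilyl)ethynyl]oct-2-en-4-yl]oxy}dimethylsilane | ICC[C@@](C)(C#C[Si](C)(C)C)[C@@H](C)[C@@H](O[Si](C)(C)C(C)(C)C)/C=C/C | intermediate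
17 | acrolein (prop-2-enal) | C=CC=O | starting material
18 | [(3R,4R,5S,6E)-5-[(tert-butyldimethylsilyl)oxy]-3,4-dimethyl-3-[(trimethylsilyl)ethynyl]oct-6-en-1-yl]lithium | [Li]CC[C@@](C)(C#C[Si](C)(C)C)[C@@H](C)[C@@H](O[Si](C)(C)C(C)(C)C)/C=C/C | intermediate
19 | (6R,7R,8S,9E)-8-[(tert-butyldimethylsilyl)oxy]-6,7-dimethyl-6-[(trimethylsilyl)ethynyl]undeca-1,9-dien-3-ol (C3 epimers of the chain, that is C8) | C=CC(O)CC[C@@](C)(C#C[Si](C)(C)C)[C@@H](C)[C@@H](O[Si](C)(C)C(C)(C)C)/C=C/C | intermediate
20 | (6R,7R,8S,9E)-8-[(tert-butyldimethylsilyl)oxy]-6-ethynyl-6,7-dimethylundeca-1,9-dien-3-ol (C3 epimers of the chain, that is C8) | C=CC(O)CC[C@@](C)(C#C)[C@@H](C)[C@@H](O[Si](C)(C)C(C)(C)C)/C=C/C | intermediate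
21 | (4aR,5R,6S)-6-[(tert-butyldimethylsilyl)oxy]-4a,5-dimethyl-2,3,4,4a,5,6-hexahydronaphthalen-2-ol (C2 epimers, that is C8) | CC(C)(C)[Si](C)(C)O[C@H]1C=CC2=CC(O)CC[C@]2(C)[C@H]1C | intermediate
22 | (4aR,5R,6S)-6-[(tert-butyldimethylsilyl)oxy]-4a,5-dimethyl-4,4a,5,6-tetrahydronaphthalen-2(3H)-one | CC(C)(C)[Si](C)(C)O[C@H]1C=CC2=CC(=O)CC[C@]2(C)[C@H]1C | intermediate
23 | lithium (4aR,5R,6S)-6-[(tert-butyldimethylsilyl)oxy]-4a,5-dimethyl-4,4a,5,6-tetrahydronaphthalen-2-olate (cross-conjugated dienolate) | CC(C)(C)[Si](C)(C)O[C@H]1C=CC2=CC(O[Li])=CC[C@]2(C)[C@H]1C | intermediate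
24 | (4aR,5R,6S)-6-[(tert-butyldimethylsilyl)oxy]-3-(2-hydroxypropan-2-yl)-4a,5-dimethyl-4,4a,5,6-tetrahydronaphthalen-2(3H)-one (C3 epimers, that is C7) | CC(C)(C)[Si](C)(C)O[C@H]1C=CC2=CC(=O)C(C(C)(C)O)C[C@]2(C)[C@H]1C | intermediate
25 | 2-[(6S,7R,8aR)-6-[(tert-butyldimethylsilyl)oxy]-7,8a-dimethyl-3-oxo-1,2,3,6,7,8a-hexahydronaphthalen-2-yl]propan-2-yl methanesulfonate (mesylate of 24) | CC(C)(C)[Si](C)(C)O[C@H]1C=CC2=CC(=O)C(C(C)(C)OS(C)(=O)=O)C[C@]2(C)[C@H]1C | intermediate
26 | (4aR,5R,6S)-6-[(tert-butyldimethylsilyl)oxy]-4a,5-dimethyl-3-(propan-2-ylidene)-4,4a,5,6-tetrahydronaphthalen-2(3H)-one | CC(C)(C)[Si](C)(C)O[C@H]1C=CC2=CC(=O)C(=C(C)C)C[C@]2(C)[C@H]1C | intermediate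
27 | (4aR,5R,6S)-6-hydroxy-4a,5-dimethyl-3-(propan-2-ylidene)-4,4a,5,6-tetrahydronaphthalen-2(3H)-one | O[C@H]1C=CC2=CC(=O)C(=C(C)C)C[C@]2(C)[C@H]1C | intermediate
28 | (S)-2-methylbutan-1-ol | CC[C@H](C)CO | starting material
29 | (S)-2-methylbutanal | CC[C@H](C)C=O | intermediate
30 | ethyl (2E,4E,6S)-6-methylocta-2,4-dienoate | CC[C@H](C)/C=C/C=C/C(=O)OCC | intermediate
31 | (2E,4E,6S)-6-methylocta-2,4-dienoic acid | CC[C@H](C)/C=C/C=C/C(=O)O | intermediate
32 | (2E,4E,6S)-6-methylocta-2,4-dienoic 2,4,6-trichlorobenzoic anhydride | CC[C@H](C)/C=C/C=C/C(=O)OC(=O)c1c(Cl)cc(Cl)cc1Cl | intermediate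
33 | (1R,2S,8aR)-1,8a-dimethyl-6-oxo-7-(propan-2-ylidene)-1,2,6,7,8,8a-hexahydronaphthalen-2-yl (2E,4E,6S)-6-methylocta-2,4-dienoate (eremophilane numbering: 3S,4R,5R) | CC[C@H](C)/C=C/C=C/C(=O)O[C@H]1C=CC2=CC(=O)C(=C(C)C)C[C@]2(C)[C@H]1C | target

Total step count: 19. Longest linear sequence: 16 (steps 1 to 15, then step 19); steps 16 to 18 make the acid side chain.

The three steps most likely to fail

1. Step 11, tandem metathesis. What may go wrong: loading of the catalyst at the C2 propenyl end, or direct attack of a propagating carbene on the terminal alkyne, either of which would lead to the five–seven fused isomer or to monocyclic trienes; ruthenium-hydride isomerisation of the C8 allylic alcohol is a further loss channel. The fallback sets out from 20 and comes back at 21, and it gives up the intramolecular relay through the alkyne. Cross enyne metathesis of 20 with ethene (RuCl2(=CHPh)(H2IMes)(PCy3), ethene 1 atm, toluene, 60–80 °C) should turn the ethynyl group into a buta-1,3-dien-2-yl group and give (6R,7R,8S,9E)-6-(buta-1,3-dien-2-yl)-8-[(tert-butyldimethylsilyl)oxy]-6,7-dimethylundeca-1,9-dien-3-ol F1. After the ethene is purged, the same catalyst at high dilution should close ring B (C9 vinyl onto the C10 methylidene) and ring A (C1 vinyl onto the C2 propenyl group) by two ordinary alkene ring-closing metatheses, with loss of ethene and propene, to give 21.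

2. Step 3, enantioselective Ireland–Claisen rearrangement. What may go wrong: incomplete control of the enolate geometry or of the enolate face at this alkynyl-substituted, fully substituted allyl terminus, giving diastereomer or enantiomer mixtures, or a rearrangement too slow at the temperatures that preserve selectivity. The fallback sets out from 5 and comes back at 8; it takes the relative configuration from the classical lithium/silicon variant and the absolute configuration from a resolution. LiN(iPr)2 in THF at −78 °C followed by Me3SiCl should give the ketene acetal with the C-methyl cis to the allyloxy oxygen, trimethyl{[(1E)-1-{[(2E)-3-methyl-5-(trimethylsilyl)pent-2-en-4-yn-1-yl]oxy}prop-1-en-1-yl]oxy}silane F2. On warming to rt this should rearrange through the same chair to the racemic silyl ester, trimethylsilyl (2R*,3R*)-2,3-dimethyl-3-[(trimethylsilyl)ethynyl]pent-4-enoate F3, which aqueous acid hydrolyses to the racemic acid, that is 8 together with its mirror image (2S,3S)-2,3-dimethyl-3-[(trimethylsilyl)ethynyl]pent-4-enoic acid F4. Crystallisation with the enantiomer of 1-phenylethylamine that gives the less soluble salt of 8 should deliver 1-phenylethylammonium (2R,3R)-2,3-dimethyl-3-[(trimethylsilyl)ethynyl]pent-4-enoate F5, and acidification returns 8.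

3. Step 6, enone reduction. What may go wrong: poor facial selectivity at C3 if the Felkin–Anh preference is weaker than expected, or competing conjugate reduction of the enone. The fallback sets out from 10 and comes back at 12; it replaces substrate control on an enone by reagent control on an ynone. CH3C≡CMgBr in THF at 0 °C should convert 10 into (5R,6R)-5,6-dimethyl-6-[(trimethylsilyl)ethynyl]oct-7-en-2-yn-4-one F6. Reduction with (R)-2-methyl-CBS-oxazaborolidine (cat.) and BH3·SMe2 in THF at −30 °C, where the slim alkynyl arm is the small group and the branched arm the large one (the same face that the Felkin–Anh model favours), should give (4R,5R,6R)-5,6-dimethyl-6-[(trimethylsilyl)ethynyl]oct-7-en-2-yn-4-ol F7. Hydroxyl-directed trans-hydroalumination with NaAlH2(OCH2CH2OMe)2 in THF at 0 °C should then reduce only the propargylic triple bond to the (E)-alkene and give 12.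

Further compounds
F1 | step 11 | (6R,7R,8S,9E)-6-(buta-1,3-dien-2-yl)-8-[(tert-butyldimethylsilyl)oxy]-6,7-dimethylundeca-1,9-dien-3-ol (C3 epimers) | C=CC(O)CC[C@@](C)(C(=C)C=C)[C@@H](C)[C@@H](O[Si](C)(C)C(C)(C)C)/C=C/C
F2 | step 3 | trimethyl{[(1E)-1-{[(2E)-3-methyl-5-(trimethylsilyl)pent-2-en-4-yn-1-yl]oxy}prop-1-en-1-yl]oxy}silane | C/C=C(/O[Si](C)(C)C)\OC/C=C(C)/C#C[Si](C)(C)C
F3 | step 3 | trimethylsilyl (2R*,3R*)-2,3-dimethyl-3-[(trimethylsilyl)ethynyl]pent-4-enoate (racemic, one enantiomer drawn) | C=C[C@@](C)(C#C[Si](C)(C)C)[C@@H](C)C(=O)O[Si](C)(C)C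
F4 | step 3 | (2S,3S)-2,3-dimethyl-3-[(trimethylsilyl)ethynyl]pent-4-enoic acid | C=C[C@](C)(C#C[Si](C)(C)C)[C@H](C)C(=O)O
F5 | step 3 | 1-phenylethylammonium (2R,3R)-2,3-dimethyl-3-[(trimethylsilyl)ethynyl]pent-4-enoate (hand of the amine not drawn) | C=C[C@@](C)(C#C[Si](C)(C)C)[C@@H](C)C(=O)[O-].CC([NH3+])c1ccccc1
F6 | step 6 | (5R,6R)-5,6-dimethyl-6-[(trimethylsilyl)ethynyl]oct-7-en-2-yn-4-one | C=C[C@@](C)(C#C[Si](C)(C)C)[C@@H](C)C(=O)C#CC
F7 | step 6 | (4R,5R,6R)-5,6-dimethyl-6-[(trimethylsilyl)ethynyl]oct-7-en-2-yn-4-ol | C=C[C@@](C)(C#C[Si](C)(C)C)[C@@H](C)[C@@H](O)C#CC
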